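## The problem

The target is (−)-quinic acid whose vicinal, trans-disposed O4 and O5 carry (E)-4-hydroxycinnamoyl (p-coumaroyl) esters, while O3 (cis to O4), the tertiary O1 and the C1 carboxyl group stay free. No ring has to be built: the cyclohexane with all four stereocentres (C1, C3, C4, C5) is the chiral-pool acid itself. The synthesis therefore creates no stereocentre and only has to leave the existing ones alone, which holds as long as nothing but O–H, O–Si and carboxyl C–O bonds is made or broken. The real difficulty is regiocontrol among four hydroxyls and one carboxyl group, above all telling O5 from O3, which flank O4 on either side. The fixed stereochemistry can steer this: the carboxyl group is cis to O5 only, so a 1,5-lactone ties up O5, and in that bicycle O3 is the single equatorial secondary hydroxyl (O4 axial, O1 tertiary) and can be silylated alone; reopening the lactone then exposes O4 and O5 together. The two aryl-conjugated enoate esters are the fragile part: base hydrolyses them or moves them to a neighbouring free hydroxyl (O4 to O3), light isomerises the E double bonds, hydrogenolysis saturates them, and the free phenols oxidise easily, so the end game must be acidic, non-reductive and short. The key step is possible because each ester carbonyl carbon sits between a ring oxygen (O4 or O5) and the sp2 α-carbon of an (E)-styryl unit, so this one carbon can be delivered as carbon monoxide between a styryl–palladium bond and the hydroxyl.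

## Retrosynthesis

**14 ⇒ 13.** Only protecting-group bonds are cut: the benzylic C–O bond of a 4-methoxybenzyl (PMB) ester, the O3–Si bond of a tert-butyldimethylsilyl (TBS) ether and the aryl O–CH2 bonds of two methoxymethyl (MOM) ethers. An all-acid-labile set is preferred to its neighbours. Hydrogenolysis would saturate the enoates, and hydroxide or basic fluoride would cleave or move them. An all-silyl set is also less safe, because aryl silyl ethers and silylethyl esters do not fall reliably under the acid that removes an alkyl silyl ether. The skeleton is not simplified; the forward reaction must remove four groups in one acidic operation without acyl migration to the freed O3.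

**13 ⇒ 5 + 10 + 11.** Both C(=O)–O bonds (to O4 and O5) and both Cα–C(=O) bonds of 13 are cut at once, giving diol 5, two molecules of (E)-styryl iodide 10 and two molecules of carbon monoxide 11; mono-ester 12 lies on the way. The neighbouring cut, at the C(=O)–O bonds alone, needs a separately made and stoichiometrically activated cinnamic acid. The carbonylative cut makes the acyl donor catalytically from a one-carbon-shorter building block, fixes the E geometry in the iodide and takes the carbonyl carbon from the cheapest source. The precursors are far simpler: 5 has no ester besides its protecting one, and 10 is a protected eight-carbon styrene. The forward reaction must acylate two adjacent secondary hydroxyls of an alcohol used as the limiting component, the second (O4) beside a silyl ether, and so has to turn over twice on each molecule of 5. It must also spare the tertiary O1, keep the alkene geometry and outrun re-closure of the lactone by O5.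

**5 ⇒ 3 (via 4).** The alkyl–oxygen bond of the PMB ester is cut, giving carboxylate 4, and 4 is traced to lactone 3 by re-forming the C(=O)–O5 bond. Direct alcoholysis of the lactone was set aside: it is an equilibrium that favours the bicycle unless the alcohol is the solvent, and it needs alkoxide, the condition under which a silyl group wanders between cis hydroxyls. Irreversible opening by one equivalent of hydroxide followed by carboxylate O-alkylation never activates the carboxyl group, so the lactone cannot return. The forward reaction must keep the silyl ether on O3.

**3 ⇒ 2 ⇒ 1.** Cutting O3–Si gives quinide 2, and cutting the lactone C–O5 bond gives (−)-quinic acid 1. The lactone is the device that separates O5 from O3; on an open-chain quinate ester these two hydroxyls silylate competitively. The forward reactions are a dehydrative lactonisation and a sterically controlled mono-silylation.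

**10 ⇒ 7 + 8 (via 9) ⇒ 6.** The C=C bond of 10 is cut into aldehyde 7 and the one-carbon unit of iodoform 8, which acts as its geminal dichromium reagent 9; 7 comes from 4-hydroxybenzaldehyde 6 by O-alkylation. Iododecarboxylation of a cinnamic acid would be pointless, since that acid already holds the carbonyl carbon. Hydrometalation of the arylalkyne is one step longer and is kept in reserve. The forward olefination must give the E iodide.

## Roads not taken

**Alternative 1:** The cut is the ring bond C1–C6, so the carbocycle is made instead of bought. Vinyl δ-lactone A1 (pyranone C3, C5, C6 = quinate C1, C3, C4) would be O-silylated at its enolate and undergo an Ireland–Claisen ring contraction. The [3,3] shift forms C1–C6, breaks the C4–O bond and gives cyclohexene acid A2 with the alkene at C4=C5. Its merits are real. Chirality is relayed from C4 to the quaternary C1 through a boat-like transition state, with bond formation on the lactone face that carries the vinyl group, so that group must be cis to the C3 silyloxy group. O1 and O3 also emerge already silylated and distinct from the still latent O4/O5. In that one respect it is better than the chosen plan, which needs a selective silylation and a lactone opening to reach the same differentiation. The weak points are larger. A1 needs its own asymmetric synthesis of a cis-disposed stereodyad. From A2 the trans-4,5-diol must still be installed on the alkene with the right facial and regiochemical sense next to an allylic silyl ether, and these are two stereocentres that 1 simply contains. The esterification, the actual problem of the target, is also left unsolved. Against this the chosen plan sets three short steps from a commercial acid that already has all four stereocentres.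

**Alternative 2:** The cut is C1–C2, re-enacting the biosynthesis. 3-Dehydroquinate synthase, with bound NAD+ and divalent cobalt supplied as CoCl2, would turn heptulosonate phosphate A3 into 3-dehydroquinic acid A4 by transient oxidation, phosphate elimination, reduction, ring opening and intramolecular aldol closure. The step is protecting-group-free, runs in water and sets C1 perfectly. The C3 carbonyl of A4 also marks C3 off from O4/O5 without any protecting group, an economy the chosen plan cannot match. Set against this, A3 is not a commodity and the enzyme must be produced. A4 is a β-hydroxy ketone that loses its 1-hydroxyl readily under the basic conditions of acylation, and its α-acyloxy ketone at C4 is epimerisable. The C3 ketone would later have to be reduced to the axial alcohol in the presence of two enoates. Finally, A4 plus that reduction is nothing other than 1, which is purchased; the chosen plan lets nature perform both operations.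

**Alternative 3:** The cut is C3–C4. SmI2 (divalent samarium) would couple the two aldehyde carbons of lactone dialdehyde A5 in a pinacol reaction; the samarium chelate would give the cis-3,4-diol and close the cyclohexane onto the γ-lactone, yielding quinide A6, identical with lactone 2 of the chosen route. The bicyclic template holds both aldehyde arms on one face, and the product enters the chosen route directly, so beyond that point the two roads are the same. The weak points lie before it. A5 already contains the C1 and C5 stereocentres and needs a multistep asymmetric synthesis. Its aldehydes are prone to epimerisation (α-acyloxy) and to retro-aldol or elimination (β-hydroxy). The coupling must select the one cis-diol that is trans to O5. SmI2 can also cleave the α-oxygen substituent at C1 reductively. The chosen plan reaches the same lactone in one acid-catalysed step from 1; the alternative would only pay for skeletal analogues or isotopologues.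

Key step: step 6

Remark on the chemistry: quinic acid positions follow the IUPAC convention, in which O3 is cis to O4, O5 is trans to O4 and cis to the carboxyl group, so the lactone bridge runs from C1 to O5.

## Route

**Step 1**
Reactants: 1 (−)-quinic acid, (1S,3R,4S,5R)-1,3,4,5-tetrahydroxycyclohexane-1-carboxylic acid
Product: 2 quinic acid 1,5-lactone (quinide; carboxyl bridged to O5, free hydroxyls on C1, C3, C4)
Conditions: p-TsOH·H2O (cat.), toluene/DMF, reflux, Dean–Stark
Reagents that add atoms: none
Why: Acid-catalysed lactonisation (intramolecular Fischer esterification); only O5 is cis to the carboxyl group and can reach it, removal of water drives the equilibrium, and no C–O bond at a stereocentre is broken.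

**Step 2**
Reactants: 2 quinic acid 1,5-lactone
Product: 3 3-O-(tert-butyldimethylsilyl)quinic acid 1,5-lactone (free hydroxyls on C1 and C4)
Conditions: TBSCl (1.1 equiv), imidazole, DMF, 0 °C to rt
Reagents that add atoms: tert-butyldimethylsilyl chloride, CC(C)(C)[Si](C)(C)Cl
Why: Regioselective O-silylation under steric control; in the bicyclic lactone O3 is the only equatorial secondary hydroxyl, O4 is axial and O1 tertiary, so one equivalent of the bulky silyl chloride should go to O3.

**Step 3**
Reactants: 3 3-O-(tert-butyldimethylsilyl)quinic acid 1,5-lactone
Product: 5 4-methoxybenzyl 3-O-(tert-butyldimethylsilyl)quinate (free hydroxyls on C1, C4, C5), via cesium 3-O-(tert-butyldimethylsilyl)quinate 4 (not isolated)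
Conditions: CsOH·H2O (1.0 equiv), THF/H2O, 0 °C; evaporate; then PMBCl, Bu4NI (cat.), DMF, rt
Reagents that add atoms: cesium hydroxide monohydrate, [Cs+].[OH-].O; 4-methoxybenzyl chloride, COc1ccc(CCl)cc1
Why: Saponification of the strained lactone by exactly one equivalent of hydroxide, then SN2 O-alkylation of the cesium carboxylate in DMF; the carboxyl group is never activated, so the lactone cannot re-form, and neutral hydroxyls are not benzylated. Hydroxide is consumed by the fast lactone opening, which should leave little alkoxide to start a silyl shift.

**Step 4**
Reactants: 6 4-hydroxybenzaldehyde
Product: 7 4-(methoxymethoxy)benzaldehyde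
Conditions: MOMCl, iPr2NEt, CH2Cl2, 0 °C to rt
Reagents that add atoms: chloromethyl methyl ether, COCCl
Why: Standard O-alkylation of a phenol to its methoxymethyl acetal; the acetal tolerates chromium reagents, amines and zerovalent palladium and is cleaved by acid at the end.

**Step 5**
Reactants: 7 4-(methoxymethoxy)benzaldehyde; 8 iodoform
Product: 10 (E)-1-(2-iodoethenyl)-4-(methoxymethoxy)benzene, via geminal dichromium carbenoid ICH(CrCl2)2 9 (not isolated)
Conditions: CrCl2 (6 equiv), CHI3 (2 equiv), THF/1,4-dioxane, 0 °C to rt
Reagents that add atoms: none
Why: Takai olefination; divalent chromium reduces iodoform to the geminal dichromium species, which adds to the aldehyde and eliminates anti to give the E vinyl iodide, as is usual for aromatic aldehydes. Any minor Z isomer must be removed before step 6.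

**Step 6**
Reactants: 5 4-methoxybenzyl 3-O-(tert-butyldimethylsilyl)quinate; 10 (E)-1-(2-iodoethenyl)-4-(methoxymethoxy)benzene; 11 carbon monoxide
Product: 13 4-methoxybenzyl 3-O-(tert-butyldimethylsilyl)-4,5-bis-O-[(E)-4-(methoxymethoxy)cinnamoyl]quinate, via 5-O-[(E)-4-(methoxymethoxy)cinnamoyl] monoester 12 (not isolated)
Conditions: 10 (3 equiv), CO (1 atm), Pd(PPh3)4 (10 mol%), Et3N (4 equiv), DMAP (0.5 equiv), DMF, 50 °C, dark
Reagents that add atoms: (E)-1-(2-iodoethenyl)-4-(methoxymethoxy)benzene (second molar equivalent of 10), I/C=C/c1ccc(OCOC)cc1; carbon monoxide (second molar equivalent of 11), [C-]#[O+]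
Why: Zerovalent palladium inserts into the C–I bond of 10 with retention, CO inserts into the styryl–palladium bond, and the resulting cinnamoyl–palladium iodide (divalent palladium) is captured by a hydroxyl of 5, either directly or after relay through an N-acylpyridinium ion formed with DMAP; Et3N takes up HI and zerovalent palladium is regenerated. The cycle runs twice on each molecule of 5, first at O5 and then at O4, so two molecules of 10 and two of CO are built into 13 and the four new bonds (two Cα–C(=O), two C(=O)–O) form in one operation. The closest known reaction type is the Heck-type alkoxycarbonylation of vinyl iodides, used here with the alcohol as the limiting component and the iodide in excess. No ring closes and no stereocentre is formed; the four ring stereocentres are untouched because only O–H bonds of 5 react. The E geometry of both enoates is carried over from 10, since oxidative addition and migratory insertion are stereoretentive. The step needs selectivity for O4 and O5, which the substrate secures: O3 is silylated and O1 is tertiary and hydrogen-bonded to the adjacent ester. The less hindered O5 should react first to give 12, which also removes the only hydroxyl able to re-close the lactone, and the excess iodide with DMAP relay should carry the slower acylation of the flanked O4. The acyl donor is present only at catalyst level, so the PMB ester, the MOM acetals and the silyl ether are not challenged.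

**Step 7**
Reactants: 13 4-methoxybenzyl 3-O-(tert-butyldimethylsilyl)-4,5-bis-O-[(E)-4-(methoxymethoxy)cinnamoyl]quinate
Product: 14 target
Conditions: TFA/H2O (9:1), anisole, 0 °C to rt, dark
Reagents that add atoms: none
Why: Global acidolysis; the PMB ester ionises to the 4-methoxybenzyl cation (trapped by anisole), the aryl MOM acetals hydrolyse and the secondary silyl ether is solvolysed, all in one acidic medium. Enoate esters are stable to aqueous acid, acyl migration is slow at low pH, and O5 is acylated so no lactone can form.

## Compound list

1 | (−)-quinic acid, (1S,3R,4S,5R)-1,3,4,5-tetrahydroxycyclohexane-1-carboxylic acid | O[C@@H]1[C@H](O)C[C@@](O)(C(=O)O)C[C@H]1O | starting material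
2 | quinic acid 1,5-lactone (quinide) | O[C@@H]1[C@H](O)C[C@@](O)(C(=O)O2)C[C@H]12 | intermediate
3 | 3-O-(tert-butyldimethylsilyl)quinic acid 1,5-lactone | O[C@@H]1[C@H](O[Si](C)(C)C(C)(C)C)C[C@@](O)(C(=O)O2)C[C@H]12 | intermediate
4 | cesium 3-O-(tert-butyldimethylsilyl)quinate | [Cs+].O[C@@H]1[C@H](O[Si](C)(C)C(C)(C)C)C[C@@](O)(C(=O)[O-])C[C@H]1O | intermediate (not isolated)
5 | 4-methoxybenzyl 3-O-(tert-butyldimethylsilyl)quinate | O[C@@H]1[C@H](O[Si](C)(C)C(C)(C)C)C[C@@](O)(C(=O)OCc2ccc(OC)cc2)C[C@H]1O | intermediate
6 | 4-hydroxybenzaldehyde | O=Cc1ccc(O)cc1 | starting material
7 | 4-(methoxymethoxy)benzaldehyde | O=Cc1ccc(OCOC)cc1 | intermediate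
8 | iodoform | IC(I)I | starting material
9 | geminal dichromium carbenoid ICH(CrCl2)2 (trivalent chromium) | IC([Cr](Cl)Cl)[Cr](Cl)Cl | intermediate (not isolated)
10 | (E)-1-(2-iodoethenyl)-4-(methoxymethoxy)benzene | I/C=C/c1ccc(OCOC)cc1 | intermediate
11 | carbon monoxide | [C-]#[O+] | starting material
12 | 4-methoxybenzyl 3-O-(tert-butyldimethylsilyl)-5-O-[(E)-4-(methoxymethoxy)cinnamoyl]quinate | O[C@@H]1[C@H](O[Si](C)(C)C(C)(C)C)C[C@@](O)(C(=O)OCc2ccc(OC)cc2)C[C@H]1OC(=O)/C=C/c1ccc(OCOC)cc1 | intermediate (not isolated)
13 | 4-methoxybenzyl 3-O-(tert-butyldimethylsilyl)-4,5-bis-O-[(E)-4-(methoxymethoxy)cinnamoyl]quinate | O=C(/C=C/c1ccc(OCOC)cc1)O[C@@H]1[C@H](O[Si](C)(C)C(C)(C)C)C[C@@](O)(C(=O)OCc2ccc(OC)cc2)C[C@H]1OC(=O)/C=C/c1ccc(OCOC)cc1 | intermediate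
14 | target | O=C(/C=C/c1ccc(O)cc1)O[C@@H]1[C@H](O)C[C@@](O)(C(=O)O)C[C@H]1OC(=O)/C=C/c1ccc(O)cc1 | target

## Step count and least certain steps

Total: 7 steps. Longest linear sequence: 5 steps (steps 1, 2, 3, 6, 7); the aryl branch (steps 4, 5) joins at step 6.

**Step 6 (key step).** The most likely failure is stalling after the first acylation. Capture of the acyl–palladium species by the flanked O4–H is slow when the alcohol is the limiting reagent, and the second turnover on the same molecule is the demanding one. Meanwhile the iodide is used up by reduction or homocoupling, and amine-promoted re-closure of the 1,5-lactone by any still free O5 competes. The fallback separates carbonylation from ester formation. Setting out from 10 and 11, hydroxycarbonylation (Pd(OAc)2, PPh3, CO, H2O, Et3N, DMF) gives (E)-3-[4-(methoxymethoxy)phenyl]prop-2-enoic acid F1, in which the unhindered nucleophile water is in excess. F1 is converted with 2,4,6-trichlorobenzoyl chloride and Et3N into the (E)-4-(methoxymethoxy)cinnamic 2,4,6-trichlorobenzoic mixed anhydride F2 (Yamaguchi activation). F2 acylates both hydroxyls of 5 in toluene with DMAP, returning to the route at 13; the carbonyl carbons still come from CO.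

**Step 3.** The most likely failure is 1,2-migration of the silyl group from O3 to O4 once the ring has opened and flipped, triggered by residual hydroxide or alkoxide. Incomplete alkylation that returns lactone on work-up is the second risk. The fallback avoids ionic base altogether. Setting out from 3, opening with Me3SnOH in 1,2-dichloroethane at 60 °C and a brief cold dilute HCl wash gives 3-O-(tert-butyldimethylsilyl)quinic acid F3. F3 is esterified at once with 4-methoxybenzyl 2,2,2-trichloroacetimidate in CH2Cl2 at rt without added promoter (the acid activates the imidate itself), returning to the route at 5.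

**Step 5.** The most likely failure is incomplete E selectivity and erratic reduction by heterogeneous CrCl2 of variable quality. A Z contaminant would be carried into a cis-coumaroyl ester that is hard to separate late. The fallback changes the origin of the geometry. Setting out from 7, Ohira–Bestmann homologation (dimethyl (1-diazo-2-oxopropyl)phosphonate, K2CO3, MeOH) gives 1-ethynyl-4-(methoxymethoxy)benzene F4. Syn-hydrozirconation of F4 with Cp2Zr(H)Cl in THF and stereoretentive iodinolysis with I2 then give the E isomer only, returning to the route at 10.

**Step 7.** The most likely failure is slow solvolysis of the hindered axial silyl ether. This forces long exposure to strong acid, during which acyl migration from O4 to the freed O3, benzylation of the liberated phenol rings by the PMB cation and light-induced E/Z isomerisation can set in. The fallback stages the deprotection. Setting out from 13, buffered HF·pyridine in THF/pyridine (0 °C to rt) removes only the silyl ether and gives 4-methoxybenzyl 4,5-bis-O-[(E)-4-(methoxymethoxy)cinnamoyl]quinate F5. A short, cold acidolysis of F5 (TFA/H2O, anisole, 0 °C) then has only the fast-cleaving PMB ester and MOM acetals to remove, returning to the route at 14.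

## Further compounds

F1 | step 6 | (E)-3-[4-(methoxymethoxy)phenyl]prop-2-enoic acid | O=C(O)/C=C/c1ccc(OCOC)cc1
F2 | step 6 | (E)-4-(methoxymethoxy)cinnamic 2,4,6-trichlorobenzoic anhydride | O=C(/C=C/c1ccc(OCOC)cc1)OC(=O)c1c(Cl)cc(Cl)cc1Cl
F3 | step 3 | 3-O-(tert-butyldimethylsilyl)quinic acid | O[C@@H]1[C@H](O[Si](C)(C)C(C)(C)C)C[C@@](O)(C(=O)O)C[C@H]1O
F4 | step 5 | 1-ethynyl-4-(methoxymethoxy)benzene | C#Cc1ccc(OCOC)cc1
F5 | step 7 | 4-methoxybenzyl 4,5-bis-O-[(E)-4-(methoxymethoxy)cinnamoyl]quinate | O=C(/C=C/c1ccc(OCOC)cc1)O[C@@H]1[C@H](O)C[C@@](O)(C(=O)OCc2ccc(OC)cc2)C[C@H]1OC(=O)/C=C/c1ccc(OCOC)cc1
A1 | alternative 1 | 3,5-bis(tert-butyldimethylsilyloxy)-6-vinyltetrahydropyran-2-one (5,6-cis; C3 configuration immaterial because it is enolised) | C=C[C@H]1OC(=O)C(O[Si](C)(C)C(C)(C)C)C[C@H]1O[Si](C)(C)C(C)(C)C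
A2 | alternative 1 | 1,3-bis(tert-butyldimethylsilyloxy)cyclohex-4-ene-1-carboxylic acid (quinate numbering) | C1=CC[C@](O[Si](C)(C)C(C)(C)C)(C(=O)O)C[C@H]1O[Si](C)(C)C(C)(C)C
A3 | alternative 2 | 3-deoxy-D-arabino-hept-2-ulosonic acid 7-phosphate | O=C(O)C(=O)C[C@@H](O)[C@H](O)[C@H](O)COP(=O)(O)O
A4 | alternative 2 | 3-dehydroquinic acid | O[C@@H]1C(=O)C[C@@](O)(C(=O)O)C[C@H]1O
A5 | alternative 3 | 5-formyl-3-hydroxy-3-(2-oxoethyl)dihydrofuran-2(3H)-one (arms cis) | O=CC[C@@](O)(C(=O)O1)C[C@@H]1C=O
A6 | alternative 3 | quinic acid 1,5-lactone (identical with 2) | O[C@@H]1[C@H](O)C[C@@](O)(C(=O)O2)C[C@H]12
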